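The synthesis rests on cutting two neighbouring bonds of ring A, O1–C8a and C4a–C4, so that the pyranone oxygen and the C4 carbonyl carbon both originate from one carboxyl group. In one operation 3,5-dimethoxybenzyne inserts into the C–O bond of a chiral alk-2-ynoic acid. This gives the ortho-hydroxyaryl ynone, which already holds C4, C3, C2, C1'–C7' and the (R)-carbinol C2'; no ring forms yet. The precursors are a 2-silylaryl triflate from 3,5-dimethoxyphenol and (R)-5-(4-methoxybenzyloxy)undec-10-en-2-ynoic acid from a kinetically resolved epoxide. Amine-relayed 6-endo closure, cross-metathesis with acrylic acid and a single BCl3 deprotection complete the target.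

Key step: step 8

Remark on the chemistry (protecting group): the C2' oxygen travels as a 4-methoxybenzyl (PMB) ether, because a silyl ether would have to outlast several equivalents of hot fluoride in step 8, whereas PMB ignores fluoride and falls off in the same BCl3 operation that frees the 5-hydroxyl, which saves a step.
Assumption (sense of resolution): with alkyl-substituted terminal epoxides the (R,R)-configured cobalt salen catalyst hydrolyses the (S)-epoxide and leaves the (R)-epoxide; salen stands for the N,N'-bis(3,5-di-tert-butylsalicylidene)cyclohexane-1,2-diamine dianion.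
Locants: chromone numbering for the bicycle; C1' (at the ring) to C9' (carboxyl) for the side chain. The target stereocentre C2' is (R).

**Fragment A: aryne precursor**

Step 1
Reactants: 1 3,5-dimethoxyphenol
Product: 2 2-bromo-3,5-dimethoxyphenol
Conditions: NBS (1.0 equiv), CH2Cl2, −78 °C → rt
Reagents that add atoms: N-bromosuccinimide, O=C1CCC(=O)N1Br
Why: Electrophilic aromatic bromination, in which NBS at low temperature should attack the less crowded position ortho to the hydroxyl (C2, equivalent to C6) rather than C4 squeezed between two methoxy groups, while one equivalent limits dibromination.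

Step 2
Reactants: 2 2-bromo-3,5-dimethoxyphenol
Product: 3 (2-bromo-3,5-dimethoxyphenoxy)trimethylsilane
Conditions: HMDS, THF, reflux; evaporate
Reagents that add atoms: hexamethyldisilazane, C[Si](C)(C)N[Si](C)(C)C
Why: O-silylation of a phenol with HMDS needs no added base and releases only a volatile by-product, so crude 3 should be usable after evaporation.

Step 3
Reactants: 3 (2-bromo-3,5-dimethoxyphenoxy)trimethylsilane
Product: 5 3,5-dimethoxy-2-(trimethylsilyl)phenyl trifluoromethanesulfonate, via lithium 2-silylphenoxide 4 (not isolated)
Conditions: n-BuLi, THF, −78 °C; then Tf2O, −78 → 0 °C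
Reagents that add atoms: trifluoromethanesulfonic anhydride, O=S(=O)(OS(=O)(=O)C(F)(F)F)C(F)(F)F
Why: Bromine–lithium exchange triggers a 1,3 O-to-C silyl shift (retro-Brook rearrangement) driven by formation of phenoxide 4, which is sulfonylated in the same flask, the standard entry to 2-silylaryl triflates.

**Fragment B: chiral alkynoic acid**

Step 4
Reactants: 6 racemic 1,2-epoxyoct-7-ene
Product: 7 (R)-1,2-epoxyoct-7-ene
Conditions: (R,R)-(salen)Co(OAc) (0.5 mol %), H2O (0.55 equiv), neat, 0 °C → rt; distil
Reagents that add atoms: none
Why: Jacobsen hydrolytic kinetic resolution, in which the trivalent cobalt salen complex hydrates the (S)-epoxide much faster than the (R)-epoxide, so that the unreacted (R)-enantiomer, which sets the only stereocentre of the target (C2'), should be recovered in high enantiomeric purity by distillation.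

Step 5
Reactants: 7 (R)-1,2-epoxyoct-7-ene; 8 lithium acetylide–ethylenediamine complex
Product: 9 (R)-dec-9-en-1-yn-4-ol
Conditions: LiC≡CH·H2NCH2CH2NH2 (1.5 equiv), DMSO, 0 °C → rt; then H2O
Reagents that add atoms: none
Why: SN2 opening of a terminal epoxide by acetylide occurs at the unsubstituted carbon and leaves the C–O bond of the stereocentre intact, so the (R) configuration is carried over unchanged.

Step 6
Reactants: 9 (R)-dec-9-en-1-yn-4-ol
Product: 10 (R)-1-[(dec-9-en-1-yn-4-yloxy)methyl]-4-methoxybenzene
Conditions: NaH (1.1 equiv), PMBCl, TBAI (cat.), THF, 0 °C → rt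
Reagents that add atoms: 4-methoxybenzyl chloride, COc1ccc(CCl)cc1
Why: Williamson etherification of the sodium alkoxide (the alcohol is far more acidic than the alkyne C–H) under iodide catalysis installs a group inert to fluoride, organolithium, amine and ruthenium carbene chemistry without touching the C–O bond of the stereocentre.

Step 7
Reactants: 10 (R)-1-[(dec-9-en-1-yn-4-yloxy)methyl]-4-methoxybenzene
Product: 12 (R)-5-[(4-methoxybenzyl)oxy]undec-10-en-2-ynoic acid, via lithium acetylide 11 (not isolated)
Conditions: n-BuLi (1.05 equiv), THF, −78 °C; CO2; then 1 M HCl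
Reagents that add atoms: carbon dioxide, O=C=O
Why: Deprotonation of the terminal alkyne and carboxylation of acetylide 11 is the standard route to alk-2-ynoic acids, and at −78 °C neither the benzylic ether nor the remote alkene is touched.

**Union and completion**

Step 8
Reactants: 5 3,5-dimethoxy-2-(trimethylsilyl)phenyl trifluoromethanesulfonate; 12 (R)-5-[(4-methoxybenzyl)oxy]undec-10-en-2-ynoic acid
Product: 14 (R)-1-(2-hydroxy-4,6-dimethoxyphenyl)-5-[(4-methoxybenzyl)oxy]undec-10-en-2-yn-1-one, via 3,5-dimethoxybenzyne 13 (not isolated)
Conditions: 5 (1.5 equiv), CsF (4 equiv), THF (dilute), 125 °C, sealed tube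
Reagents that add atoms: none
Why: Fluoride removes the trimethylsilyl group of 5 and triflate departs, releasing aryne 13, to which the carboxylate of 12 adds through oxygen. The aryl anion so formed sits ortho to its own ester and attacks the ester carbonyl through a strained four-membered alkoxide, whose opening shifts the acyl group from O to C and frees the phenoxide, so that O1–C8a and C4a–C4 arise in one pot. The closest known reaction type is the formal insertion of arynes into the C–O bond of carboxylic acids (an anionic Fries-type 1,3-acyl shift), which has been shown for aromatic, alkenoic and alk-2-ynoic acids. No ring is closed and no stereocentre is created, and C5 of the acid is a remote spectator that cannot epimerise. Regioselectivity is required and is secured by the methoxy group next to the triple bond, which distorts the aryne and inductively stabilises negative charge on the adjacent carbon (future C4a), so that oxygen binds the far carbon (future C8a). Chemoselectivity (acyl shift faster than protonation of the aryl anion) is served by heat, dilution and excess CsF that holds the acid as its salt, and the PMB ether is indifferent to fluoride.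

Step 9
Reactants: 14 (R)-1-(2-hydroxy-4,6-dimethoxyphenyl)-5-[(4-methoxybenzyl)oxy]undec-10-en-2-yn-1-one
Product: 16 (R)-5,7-dimethoxy-2-{2-[(4-methoxybenzyl)oxy]oct-7-en-1-yl}-4H-chromen-4-one, via diethylamino enone 15 (not isolated)
Conditions: Et2NH (5 equiv), EtOH, rt → 60 °C
Reagents that add atoms: none
Why: Aza-Michael addition of the secondary amine to the ynone gives β-amino enone 15, and intramolecular addition–elimination by the phenol at that same carbon (C2) expels Et2NH, which enforces the six-membered 6-endo outcome over 5-exo aurone formation with a base too weak to disturb the C2' ether.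

Step 10
Reactants: 16 (R)-5,7-dimethoxy-2-{2-[(4-methoxybenzyl)oxy]oct-7-en-1-yl}-4H-chromen-4-one; 17 acrylic acid
Product: 18 (R,E)-9-(5,7-dimethoxy-4-oxo-4H-chromen-2-yl)-8-[(4-methoxybenzyl)oxy]non-2-enoic acid
Conditions: acrylic acid (3 equiv), second-generation Hoveyda–Grubbs catalyst (5 mol %), CH2Cl2, 40 °C
Reagents that add atoms: none
Why: Olefin cross-metathesis between an unhindered terminal alkene and an electron-poor acrylic partner that barely homodimerises is a well-established selective pairing that should give the (E)-enoic acid under thermodynamic control, the endocyclic C2=C3 bond being too substituted and electron-poor to take part.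

Step 11
Reactants: 18 (R,E)-9-(5,7-dimethoxy-4-oxo-4H-chromen-2-yl)-8-[(4-methoxybenzyl)oxy]non-2-enoic acid
Product: 19 Penithochromone T, (R,E)-8-hydroxy-9-(5-hydroxy-7-methoxy-4-oxo-4H-chromen-2-yl)non-2-enoic acid
Conditions: BCl3 (5 equiv), pentamethylbenzene (3 equiv), CH2Cl2, −78 → 0 °C; then H2O
Reagents that add atoms: none
Why: Chelation-directed ether cleavage, in which BCl3 held between the C4 carbonyl and the peri 5-methoxy oxygen lets chloride remove only that methyl group while the unchelated 7-methyl ether stays, and the same Lewis acid ionises the electron-rich PMB ether at low temperature with its cation intercepted by pentamethylbenzene (Friedel–Crafts scavenging), so the C2'–O bond and the (R) configuration are untouched.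

**Compound list**

1 | 3,5-dimethoxyphenol | COc1cc(O)cc(OC)c1 | starting material
2 | 2-bromo-3,5-dimethoxyphenol | COc1cc(O)c(Br)c(OC)c1 | intermediate
3 | (2-bromo-3,5-dimethoxyphenoxy)trimethylsilane | COc1cc(O[Si](C)(C)C)c(Br)c(OC)c1 | intermediate
4 | lithium 3,5-dimethoxy-2-(trimethylsilyl)phenoxide (lithium 2-silylphenoxide) | [Li+].[O-]c1cc(OC)cc(OC)c1[Si](C)(C)C | intermediate
5 | 3,5-dimethoxy-2-(trimethylsilyl)phenyl trifluoromethanesulfonate | COc1cc(OC)c([Si](C)(C)C)c(OS(=O)(=O)C(F)(F)F)c1 | intermediate
6 | racemic 1,2-epoxyoct-7-ene | C=CCCCCC1CO1 | starting material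
7 | (R)-1,2-epoxyoct-7-ene | C=CCCCC[C@@H]1CO1 | intermediate
8 | lithium acetylide–ethylenediamine complex | [Li+].[C-]#C.NCCN | starting material
9 | (R)-dec-9-en-1-yn-4-ol | C#CC[C@H](O)CCCCC=C | intermediate
10 | (R)-1-[(dec-9-en-1-yn-4-yloxy)methyl]-4-methoxybenzene | C#CC[C@H](OCc1ccc(OC)cc1)CCCCC=C | intermediate
11 | lithium acetylide of 10 | [Li+].[C-]#CC[C@H](OCc1ccc(OC)cc1)CCCCC=C | intermediate
12 | (R)-5-[(4-methoxybenzyl)oxy]undec-10-en-2-ynoic acid | OC(=O)C#CC[C@H](OCc1ccc(OC)cc1)CCCCC=C | intermediate
13 | 3,5-dimethoxybenzyne (1,2-didehydro-3,5-dimethoxybenzene) | COC1=CC(OC)=CC#C1 | intermediate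
14 | (R)-1-(2-hydroxy-4,6-dimethoxyphenyl)-5-[(4-methoxybenzyl)oxy]undec-10-en-2-yn-1-one | COc1cc(O)c(C(=O)C#CC[C@H](OCc2ccc(OC)cc2)CCCCC=C)c(OC)c1 | intermediate
15 | (R,E)-3-(diethylamino)-1-(2-hydroxy-4,6-dimethoxyphenyl)-5-[(4-methoxybenzyl)oxy]undeca-2,10-dien-1-one (diethylamino enone; alkene geometry without consequence) | COc1cc(O)c(C(=O)/C=C(/N(CC)CC)C[C@H](OCc2ccc(OC)cc2)CCCCC=C)c(OC)c1 | intermediate
16 | (R)-5,7-dimethoxy-2-{2-[(4-methoxybenzyl)oxy]oct-7-en-1-yl}-4H-chromen-4-one | COc1cc(OC)c2c(=O)cc(C[C@H](OCc3ccc(OC)cc3)CCCCC=C)oc2c1 | intermediate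
17 | acrylic acid | C=CC(=O)O | starting material
18 | (R,E)-9-(5,7-dimethoxy-4-oxo-4H-chromen-2-yl)-8-[(4-methoxybenzyl)oxy]non-2-enoic acid | COc1cc(OC)c2c(=O)cc(C[C@H](OCc3ccc(OC)cc3)CCCC/C=C/C(=O)O)oc2c1 | intermediate
19 | Penithochromone T, (R,E)-8-hydroxy-9-(5-hydroxy-7-methoxy-4-oxo-4H-chromen-2-yl)non-2-enoic acid | COc1cc(O)c2c(=O)cc(C[C@H](O)CCCC/C=C/C(=O)O)oc2c1 | target

Total step count: 11.
Longest linear sequence: 8 (steps 4–11, from epoxide 6).

**Steps most likely to fail**

1. Step 8 (key step).
- What may go wrong: the aryl anion captures a proton before the acyl shift (plain O-arylation of the acid). The alkynoate may also lose CO2 thermally, or the phenoxide may attack the triple bond early and unselectively in the hot basic medium.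
- Fallback: palladium-catalysed carbonylative annulation. It sets out from phenol 1 and alkyne 10 and returns at chromone 16.
- Iodination of 1 with N-iodosuccinimide in CH2Cl2 at low temperature should give 2-iodo-3,5-dimethoxyphenol F1.
- F1, alkyne 10 and CO are then coupled with catalytic PdCl2(dppf) in Et2NH. Oxidative addition to zerovalent palladium, CO insertion and alkynylation build ynone 14 in the flask, and the amine solvent relays it through 15 to 16.
- C4 then comes from CO, and steps 7–9 are bypassed.

2. Step 11.
- What may go wrong: the boron-bound C2' oxygen is eliminated toward the conjugated 2-alkenylchromone. The arylmethyl cation may also transfer onto ring A, or the 5-O/7-O selectivity may erode if the mixture has to be warmed.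
- Fallback: orthogonal two-stage release. It sets out from 18 and returns at 19.
- Oxidative PMB removal with DDQ in CH2Cl2/pH 7 buffer should give (R,E)-9-(5,7-dimethoxy-4-oxo-4H-chromen-2-yl)-8-hydroxynon-2-enoic acid F2.
- The chelated 5-methyl ether alone is then cut by iodide under magnesium chelation (MgI2·OEt2, THF, gentle heating). This is a much weaker Lewis acid that releases no carbocation.

3. Step 10.
- What may go wrong: the catalyst decays in the presence of the free acid. The double bond may also migrate before metathesis, which leads to chain shortening, or the terminal alkene may homodimerise.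
- Fallback: oxidative cleavage followed by condensation. It sets out from 16 and returns at 18.
- Lemieux–Johnson cleavage of the terminal alkene (OsO4 cat., NaIO4, 2,6-lutidine, dioxane/H2O) should give (R)-7-(5,7-dimethoxy-4-oxo-4H-chromen-2-yl)-6-[(4-methoxybenzyl)oxy]heptanal F3.
- Doebner–Knoevenagel condensation with malonic acid in pyridine passes through (R)-2-{7-(5,7-dimethoxy-4-oxo-4H-chromen-2-yl)-6-[(4-methoxybenzyl)oxy]heptylidene}malonic acid F4, which decarboxylates on warming to the (E)-acid 18.

**Further compounds**

F1 | step 8 | 2-iodo-3,5-dimethoxyphenol | COc1cc(O)c(I)c(OC)c1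
F2 | step 11 | (R,E)-9-(5,7-dimethoxy-4-oxo-4H-chromen-2-yl)-8-hydroxynon-2-enoic acid | COc1cc(OC)c2c(=O)cc(C[C@H](O)CCCC/C=C/C(=O)O)oc2c1
F3 | step 10 | (R)-7-(5,7-dimethoxy-4-oxo-4H-chromen-2-yl)-6-[(4-methoxybenzyl)oxy]heptanal | COc1cc(OC)c2c(=O)cc(C[C@H](OCc3ccc(OC)cc3)CCCCC=O)oc2c1
F4 | step 10 | (R)-2-{7-(5,7-dimethoxy-4-oxo-4H-chromen-2-yl)-6-[(4-methoxybenzyl)oxy]heptylidene}malonic acid | COc1cc(OC)c2c(=O)cc(C[C@H](OCc3ccc(OC)cc3)CCCCC=C(C(=O)O)C(=O)O)oc2c1
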